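Hold a closed flask against a stirred tank of the same 30 s and ask which one lets less target drain to its isomer.

common to all: starting material 1.4 M

| run | time | remark |
|---|---|---|
| south-west | 30 s | a closed flask charged with all of it at once and left for 30 s |
| south-east |  | one stirred flow tank at steady state, fed with the mixture as stated, mean residence time 30 s |

- the set-up with the highest share of target in all that became target or isomer of the product, at the outlet or at the end ("none" if the first two lie within 2 percentage points) (south-west / south-east / none)
- share of target in all that became target or isomer of the product, at the outlet or at the end, south-west
- share of target in all that became target or isomer of the product, at the outlet or at the end, south-east

    starting material ⇌ other conformer (K1 = 0.098, k1 = 0.0062 /s)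
    starting material → target (k2 = 0.016 /s)
    other conformer → isomer of the product (k3 = 0.017 /s)
    target ⇌ isomer of the product (K4 = 4.3, k4 = 0.011 /s)
    other conformer ⇌ dormant form (K5 = 15, k5 = 0.0020 /s)

Turn the vessel first. Write the isomer balance of the tank: at steady state the outflow removes isomer as fast as the step from target to isomer makes it, net of its way back. Isomer per target is then the forward constant times the residence time, divided by one plus that product over 4.3. Call this the drain ratio, 0.306. From it take the kept share, the part of target plus isomer that is target, with the step from target to isomer counted as the one source of isomer and so equal to one over one plus the drain ratio: 76.5%, a selectivity in the usual term.

Now integrate for the closed flask. Let the starting material fall at 0.0222 /s, its two forward steps with no return, and let each portion of target drain by the forward step for the time remaining. The same share comes to 83.6%. So my reckoning keeps more in the closed flask than in the tank, by 7.1 percentage points, which is wider than the margin, and I commit to south-west.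

Then turn the residence time of the tank to ten times its value. The drain ratio becomes 1.87 and the kept share 34.9%.

The forecast names south-west, with 80.2% (range 78.5% to 82%) for the closed flask and 72.7% (71% to 74.5%) for the tank, on the ground that “the broad residence-time spread of the stirred tank gives more over-conversion”. Its figures stand lower than mine, and for the tank the difference is 3.8 points.

The closed flask gives 80.1% and the tank 72.7%, so south-west is best.

At the tank outlet the readings are 8.85% isomer and 23.6% target, in percent of the charge. That is 0.375 isomer per target, more than the drain ratio of 0.306. Put the kept share to the tank at ten times the residence time: it falls from 76.5% to 34.9%, and that tank holds 33.5%.

The numbers of this flask come from no measurement; the flask was simulated.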